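Take the charge of first end groups as the unit, and count links, second end groups and unlinked first ends as fractions of it.

the same everywhere: first end groups 0.032 M
- noon: second end groups 0.0352 M; the very flask that is asked about, followed so far
- summer: second end groups 0.018 M; run made earlier
- flask: second end groups 0.0352 M; time 6.0 h

- noon (time / min: links / %, first end groups / %): 15.0: 31.8, 29.3; 40.0: 50.5, 22.7; 80.0: 56.5, 18.9; 120: 59.4, 16.9; 180: 59.3, 18.2; 240: 60.8, 17.2; 300: 60.5, 16.7
- summer (time / min: links / %, first end groups / %): 1.00: 1.5, 66.7; 3.00: 5.1, 46.0; 6.00: 8.5, 41.5; 8.00: 13.6, 38.7; 12.0: 16.3, 36.4; 15.0: 18.4, 37.3; 20.0: 23.0, 36.5

(scatter of a reading: 1 percentage point)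

- delta: at 6.0 h add second end groups, 50.0% of the amount charged, then wait 2.0 h
- beta: change nothing and wait 2.0 h more
- gamma: at 6.0 h add first end groups, 50.0% of the amount charged, then wait 2.0 h
- theta: at 6.0 h take out 90% of the links then present, then wait 2.0 h

- removed links is counted in
- steps under discussion: first end groups + second end groups <-> links + released group; second end groups -> decomposed reagent; released group -> by-product carried off; first end groups <-> dormant form
- additions bring no volume worth counting

- links, in percent of the first end groups first charged, at 6.0 h
- the remedy with the largest gain of links, or "none" below 2 percentage points (delta / beta / gamma / theta / none)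
- links present, with what was taken out counted in, in percent of the first end groups first charged, after gamma
- links present, with what was taken out counted in, in percent of the first end groups first charged, after theta

Get the plateau of the noon flask by two separate ways. The last three link readings average 60.2%. The second way leaves the noon links column aside. In the summer run, take what is neither free nor link over the last three readings as dormant, which gives 1.20 dormant per free end. Apply that to the last three free readings of the noon flask, and 61.8% remains for links. The two part by 1.6 percentage points, while one point of scatter on a free reading counts 2.20 times in the second way, so commit to 60.2%.

Flat links in the noon flask could mean dead reagent or a balanced way back; take dead reagent. Let a be the pool of unlinked first ends, free and dormant together. If dormant keeps step with free, each bit of second end groups lost becomes links in the share a/(a+m). Summed over a run, the reagent spent is b = L + m ln(a/(a−L)). Here m is the split level 0.541, the pool at which second end groups are lost equally to links and to decomposition, reckoned from b = 1.10 and a = 1.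

Delta puts 0.550 of fresh reagent onto a pool of 39.8%. Start from the middle of that pool and correct once by the slope of the sum: the gain is 19 points. Beta, gamma and theta bring no reagent, so with dead reagent links stay at 60.2% after gamma and after theta.

The forecast gives 60.5%, chooses delta, and has 60.7% after gamma and 60.7% after theta: “With released group carried off and the plateau so abrupt, I favour decomposition”.

The flask gives 60.8%, and delta is best, with a gain of 18 points; gamma gives 60.8% and theta 60.8%.

    first end groups + second end groups ⇌ links + released group (K = 170, k = 0.0359 L mol⁻¹ s⁻¹)
    second end groups → decomposed reagent (k = 2.81 × 10⁻⁴ s⁻¹)
    released group → by-product carried off (k = 0.00779 s⁻¹)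
    first end groups ⇌ dormant form (K = 1.21, k = 0.00784 s⁻¹)

At 12.9 min the forward link step alone halves second end groups in 33 min, and decomposition alone in 41.1 min, which is longer but close. Second end groups, the limiting reagent in the flask, stand at 0% of their own charge at 360 min. Through the split level 0.541, the 60.8% of links calls for 0.507 of decomposed reagent, and the flask holds 0.492. The neighbour charged with 0.014 M of second end groups reaches 27.3% links, which calls for 0.172, and it holds 0.164.

All runs were generated by integration from invented constants; scatter was added.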